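**Retrosynthetic overview**

1. The target is (2S,3S)-trans-5-allyl-3-methyl-2-(3,4,5-trimethoxyphenyl)-2,3-dihydrobenzofuran-6-ol (17). The plan rests on the unit O1–C2(aryl)–C3(–CH3)–C3a of its dihydrofuran ring, which is O1–C2–C3–C4–C4a of a 2-arylchroman-4-one with C4 pushed out of the ring. The furan ring is therefore a contracted pyranone ring, and the C3 methyl carbon is the former carbonyl carbon.
2. Late stage: O6–H from O6–benzyl; C5–allyl from C5–Br (Stille); C3–CH3 from C3–CO2CH3 (reduction, mesylate, hydride).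
3. Key disconnection: the C3–C3a bond and the five-membered ring come from (S)-flavanone 8 by a 1,2-shift of ring A carbon C4a from C4 to C3, induced by trivalent iodine. C2 relays its configuration to C3.
4. Flavanone 8: the C2–aryl bond comes from chromone 6 and boronic acid 7 by enantioselective conjugate addition. The pyranone ring comes from acetophenone 4 via its enaminone, and 4 from 2,4-dihydroxyacetophenone 1 by C5 bromination and 4-O-benzylation.
5. Ring order: ring A is bought, the pyranone ring is closed in step 3, ring B is attached in step 4, and the pyranone ring is contracted to the dihydrofuran in step 5.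

Key step: step 5

Remark (assumption): the sense of induction of t-BuPyOx on chromones is taken to match that on 3-substituted cyclohexenones, where the (S)-ligand gives the (R)-adduct. The (R)-ligand is therefore specified for 2S. The configuration of 8 should be confirmed (the bromine atom allows an X-ray assignment) and the ligand enantiomer exchanged if needed. Compounds 5–10 carry chromane numbering, compounds 11–17 benzofuran numbering.

**Route**

Step 1
Reactants: 1 2,4-dihydroxyacetophenone
Product: 2 1-(5-bromo-2,4-dihydroxyphenyl)ethan-1-one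
Conditions: NBS (1.0 equiv), MeCN, 0 °C to rt
Reagents that add atoms: N-bromosuccinimide, O=C1CCC(=O)N1Br
Why: Electrophilic aromatic bromination; C5 is para to the chelated 2-OH, ortho to the 4-OH and less hindered than C3 between the two oxygens, so one equivalent of NBS should brominate there.

Step 2
Reactants: 2 1-(5-bromo-2,4-dihydroxyphenyl)ethan-1-one; 3 benzyl bromide
Product: 4 1-[4-(benzyloxy)-5-bromo-2-hydroxyphenyl]ethan-1-one
Conditions: K2CO3 (1.2 equiv), acetone, reflux
Reagents that add atoms: benzyl bromide (3), BrCc1ccccc1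
Why: Williamson ether synthesis; the 2-OH is hydrogen-bonded to the acetyl carbonyl and far less nucleophilic, so only the 4-OH should be alkylated.

Step 3
Reactants: 4 1-[4-(benzyloxy)-5-bromo-2-hydroxyphenyl]ethan-1-one
Product: 6 7-(benzyloxy)-6-bromo-4H-chromen-4-one, via enaminone 5 (not isolated)
Conditions: Me2NCH(OMe)2 (2 equiv), toluene, 100 °C; concentrate; then conc. HCl, CH2Cl2, 40 °C
Reagents that add atoms: N,N-dimethylformamide dimethyl acetal, COC(OC)N(C)C
Why: Enaminone condensation of the methyl ketone with the formamide acetal, then acid-promoted conjugate addition of the phenol and loss of dimethylamine (addition–elimination) close the pyranone ring; benzyl ether and aryl bromide are inert.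

Step 4
Reactants: 6 7-(benzyloxy)-6-bromo-4H-chromen-4-one; 7 3,4,5-trimethoxyphenylboronic acid (2 equiv)
Product: 8 (S)-7-(benzyloxy)-6-bromo-2-(3,4,5-trimethoxyphenyl)chroman-4-one
Conditions: Pd(OCOCF3)2 (5 mol %), (R)-t-BuPyOx (6 mol %), NH4PF6 (30 mol %), H2O (5 equiv), ClCH2CH2Cl, 60 °C
Reagents that add atoms: 3,4,5-trimethoxyphenylboronic acid (7), COc1cc(B(O)O)cc(OC)c1OC
Why: Asymmetric conjugate addition of an arylboronic acid catalysed by divalent palladium with a pyridine–oxazoline ligand (Hayashi–Miyaura-type 1,4-addition): transmetalation, enantioface-selective insertion of the chromone C2=C3 bond under control of the ligand sets C2 as S, and water protonates the palladium enolate; the aryl bromide should survive because no zerovalent palladium takes part in the cycle.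

Step 5
Reactants: 8 (S)-7-(benzyloxy)-6-bromo-2-(3,4,5-trimethoxyphenyl)chroman-4-one
Product: 12 methyl (2S,3S)-6-(benzyloxy)-5-bromo-2-(3,4,5-trimethoxyphenyl)-2,3-dihydrobenzofuran-3-carboxylate, via methyl enol ether 9 (not isolated), via trans iodanyl ketal 10 (not isolated), via trimethyl orthoester 11 (not isolated)
Conditions: PhI(OAc)2 (1.3 equiv), conc. H2SO4 (0.5 equiv), HC(OMe)3, 0 °C to rt; then H2O
Reagents that add atoms: trimethyl orthoformate, COC(OC)OC; water, O
Why: Acid and HC(OMe)3 convert the C4 ketone of 8 into methyl enol ether 9, the trivalent iodine electrophile adds to C3 on the face away from the C2 aryl group, and methanol traps the oxocarbenium ion as ketal 10, in which C3–I and C2–aryl are trans and both equatorial. The equatorial C3–I bond is antiperiplanar to the ring bond C4–C4a, so ring A carbon C4a shifts from C4 to C3 through a bridged phenonium-type transition state with loss of PhI and inversion at C3, C4 leaving the ring as a dimethoxycarbenium ion that is taken up as orthoester 11 and hydrolysed to the methyl ester on work-up. The closest known reaction type is the oxidative ring contraction of flavanones, and the related 1,2-aryl shift of aryl alkyl ketones, with trivalent iodine or trivalent thallium reagents in trimethyl orthoformate. The five-membered ring therefore closes by contraction of the pyranone ring (formation of C3–C3a in a 1,2-shift) and not by a cyclisation. The new stereocentre C3 is controlled by C2, since anti iodination followed by invertive shift puts the ester trans to the aryl group, which is also the isomer favoured if the acidic C3–H equilibrates. The step needs shift of ring A in preference to shift of ring B (isoflavone), dehydrogenation (flavone) and acid opening to the chalcone (loss of C2): C4a carries O1 ortho and the benzyloxy group para, ring B has two meta methoxy groups and its C2–aryl bond is not antiperiplanar to C3–I in the diequatorial conformer, the C6 bromine blocks the most nucleophilic arene position, and excess orthoformate makes enol ether formation faster than ring opening.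

Step 6
Reactants: 12 methyl (2S,3S)-6-(benzyloxy)-5-bromo-2-(3,4,5-trimethoxyphenyl)-2,3-dihydrobenzofuran-3-carboxylate
Product: 13 [(2S,3R)-6-(benzyloxy)-5-bromo-2-(3,4,5-trimethoxyphenyl)-2,3-dihydrobenzofuran-3-yl]methanol
Conditions: LiAlH4 (1.2 equiv), THF, 0 °C; then H2O, aq. NaOH
Reagents that add atoms: none
Why: Hydride reduction of the ester; addition to the carbonyl at 0 °C is faster than enolisation, so C3 should not epimerise and the ring should not open by β-elimination, the aryl bromide is inert at this temperature, and the descriptor at C3 changes to R only through the priority change.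

Step 7
Reactants: 13 [(2S,3R)-6-(benzyloxy)-5-bromo-2-(3,4,5-trimethoxyphenyl)-2,3-dihydrobenzofuran-3-yl]methanol
Product: 14 [(2S,3R)-6-(benzyloxy)-5-bromo-2-(3,4,5-trimethoxyphenyl)-2,3-dihydrobenzofuran-3-yl]methyl methanesulfonate
Conditions: MsCl (1.3 equiv), Et3N (2 equiv), CH2Cl2, 0 °C
Reagents that add atoms: methanesulfonyl chloride, CS(=O)(=O)Cl
Why: Sulfonylation of the unhindered primary alcohol; no stereocentre is touched.

Step 8
Reactants: 14 [(2S,3R)-6-(benzyloxy)-5-bromo-2-(3,4,5-trimethoxyphenyl)-2,3-dihydrobenzofuran-3-yl]methyl methanesulfonate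
Product: 15 (2S,3S)-6-(benzyloxy)-5-bromo-3-methyl-2-(3,4,5-trimethoxyphenyl)-2,3-dihydrobenzofuran
Conditions: LiEt3BH (2.5 equiv), THF, 0 °C to rt; then H2O
Reagents that add atoms: none
Why: SN2 displacement of the primary sulfonate by the strongly nucleophilic, weakly basic hydride should outrun elimination and leave the aryl bromide alone at this temperature; C3 is not involved and reverts to the descriptor S by priority only.

Step 9
Reactants: 15 (2S,3S)-6-(benzyloxy)-5-bromo-3-methyl-2-(3,4,5-trimethoxyphenyl)-2,3-dihydrobenzofuran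
Product: 16 (2S,3S)-5-allyl-6-(benzyloxy)-3-methyl-2-(3,4,5-trimethoxyphenyl)-2,3-dihydrobenzofuran
Conditions: allyltributylstannane (1.5 equiv), Pd(PPh3)4 (5 mol %), degassed toluene, 110 °C; aq. KF work-up
Reagents that add atoms: allyltributylstannane, C=CC[Sn](CCCC)(CCCC)CCCC
Why: Stille cross-coupling (oxidative addition of zerovalent palladium into C5–Br, allyl transfer from tin, reductive elimination) under neutral conditions that leave both stereocentres and the benzyl ether untouched.

Step 10
Reactants: 16 (2S,3S)-5-allyl-6-(benzyloxy)-3-methyl-2-(3,4,5-trimethoxyphenyl)-2,3-dihydrobenzofuran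
Product: 17 (2S,3S)-5-allyl-3-methyl-2-(3,4,5-trimethoxyphenyl)-2,3-dihydrobenzofuran-6-ol
Conditions: BCl3 (2 equiv), pentamethylbenzene (3 equiv), CH2Cl2, −78 °C; then CHCl3/MeOH, −78 °C to rt
Reagents that add atoms: none
Why: Lewis acid cleavage of the aryl benzyl ether with a non-Lewis-basic cation scavenger; BCl3 activates the primary benzyl ether at −78 °C and pentamethylbenzene takes up the benzyl cation by Friedel–Crafts alkylation, so the allyl group, the methyl ethers and the electron-rich rings should be spared.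

**Compound list**

1 | 2,4-dihydroxyacetophenone | CC(=O)c1ccc(O)cc1O | starting material
2 | 1-(5-bromo-2,4-dihydroxyphenyl)ethan-1-one | CC(=O)c1cc(Br)c(O)cc1O | intermediate
3 | benzyl bromide | BrCc1ccccc1 | starting material
4 | 1-[4-(benzyloxy)-5-bromo-2-hydroxyphenyl]ethan-1-one | CC(=O)c1cc(Br)c(OCc2ccccc2)cc1O | intermediate
5 | (E)-1-[4-(benzyloxy)-5-bromo-2-hydroxyphenyl]-3-(dimethylamino)prop-2-en-1-one (enaminone, not isolated) | CN(C)/C=C/C(=O)c1cc(Br)c(OCc2ccccc2)cc1O | intermediate
6 | 7-(benzyloxy)-6-bromo-4H-chromen-4-one | O=c1ccoc2cc(OCc3ccccc3)c(Br)cc12 | intermediate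
7 | 3,4,5-trimethoxyphenylboronic acid | COc1cc(B(O)O)cc(OC)c1OC | starting material
8 | (S)-7-(benzyloxy)-6-bromo-2-(3,4,5-trimethoxyphenyl)chroman-4-one | O=C1C[C@@H](c2cc(OC)c(OC)c(OC)c2)Oc2cc(OCc3ccccc3)c(Br)cc21 | intermediate
9 | (S)-7-(benzyloxy)-6-bromo-4-methoxy-2-(3,4,5-trimethoxyphenyl)-2H-chromene (methyl enol ether, not isolated) | COC1=C[C@@H](c2cc(OC)c(OC)c(OC)c2)Oc2cc(OCc3ccccc3)c(Br)cc21 | intermediate
10 | acetoxy[(2R,3R)-7-(benzyloxy)-6-bromo-4,4-dimethoxy-2-(3,4,5-trimethoxyphenyl)chroman-3-yl]phenyl-λ3-iodane (2,3-trans, not isolated) | COC1(OC)[C@H](I(OC(C)=O)c2ccccc2)[C@@H](c2cc(OC)c(OC)c(OC)c2)Oc2cc(OCc3ccccc3)c(Br)cc21 | intermediate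
11 | (2S,3S)-6-(benzyloxy)-5-bromo-3-(trimethoxymethyl)-2-(3,4,5-trimethoxyphenyl)-2,3-dihydrobenzofuran (orthoester, not isolated) | Brc1cc2c(cc1OCc1ccccc1)O[C@H](c1cc(OC)c(OC)c(OC)c1)[C@H]2C(OC)(OC)OC | intermediate
12 | methyl (2S,3S)-6-(benzyloxy)-5-bromo-2-(3,4,5-trimethoxyphenyl)-2,3-dihydrobenzofuran-3-carboxylate (trans) | Brc1cc2c(cc1OCc1ccccc1)O[C@H](c1cc(OC)c(OC)c(OC)c1)[C@H]2C(=O)OC | intermediate
13 | [(2S,3R)-6-(benzyloxy)-5-bromo-2-(3,4,5-trimethoxyphenyl)-2,3-dihydrobenzofuran-3-yl]methanol | Brc1cc2c(cc1OCc1ccccc1)O[C@H](c1cc(OC)c(OC)c(OC)c1)[C@H]2CO | intermediate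
14 | [(2S,3R)-6-(benzyloxy)-5-bromo-2-(3,4,5-trimethoxyphenyl)-2,3-dihydrobenzofuran-3-yl]methyl methanesulfonate | Brc1cc2c(cc1OCc1ccccc1)O[C@H](c1cc(OC)c(OC)c(OC)c1)[C@H]2COS(C)(=O)=O | intermediate
15 | (2S,3S)-6-(benzyloxy)-5-bromo-3-methyl-2-(3,4,5-trimethoxyphenyl)-2,3-dihydrobenzofuran | Brc1cc2c(cc1OCc1ccccc1)O[C@H](c1cc(OC)c(OC)c(OC)c1)[C@H]2C | intermediate
16 | (2S,3S)-5-allyl-6-(benzyloxy)-3-methyl-2-(3,4,5-trimethoxyphenyl)-2,3-dihydrobenzofuran | C=CCc1cc2c(cc1OCc1ccccc1)O[C@H](c1cc(OC)c(OC)c(OC)c1)[C@H]2C | intermediate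
17 | (2S,3S)-5-allyl-3-methyl-2-(3,4,5-trimethoxyphenyl)-2,3-dihydrobenzofuran-6-ol | C=CCc1cc2c(cc1O)O[C@H](c1cc(OC)c(OC)c(OC)c1)[C@H]2C | target

**Step count and risks**

Total step count: 10. Longest linear sequence: 10 steps (1 to 17).

Steps most likely to fail:

Step 5 (ring contraction). The aryl shift may go astray: ring B may shift from C2 to C3 and lead to the isoflavone, the ketal may lose hydrogen to the flavone, or acid may open 8 to the chalcone and erode C2. The fallback builds the same ester by C–H insertion instead of ring contraction; it sets out from 4 and returns at 12. The chelated phenol of 4 would be alkylated with 3,4,5-trimethoxybenzyl chloride (K2CO3, KI, DMF, 60 °C) to give 1-[4-(benzyloxy)-5-bromo-2-[(3,4,5-trimethoxybenzyl)oxy]phenyl]ethan-1-one F1. Oxidative rearrangement of this aryl methyl ketone with trivalent thallium nitrate, Tl(NO3)3·3H2O, in HC(OMe)3/MeOH should give methyl 2-[4-(benzyloxy)-5-bromo-2-[(3,4,5-trimethoxybenzyl)oxy]phenyl]acetate F2. Diazo transfer (4-acetamidobenzenesulfonyl azide, DBU, MeCN) would give methyl 2-[4-(benzyloxy)-5-bromo-2-[(3,4,5-trimethoxybenzyl)oxy]phenyl]-2-diazoacetate F3. The dirhodium carboxylate Rh2(S-PTTL)4, or its enantiomer, whichever delivers 2S, in toluene at −78 °C should then effect enantioselective intramolecular 1,5 C–H insertion of the rhodium carbenoid into the benzylic OCH2 group. This closes the dihydrofuran as methyl (2S,3R)-cis-6-(benzyloxy)-5-bromo-2-(3,4,5-trimethoxyphenyl)-2,3-dihydrobenzofuran-3-carboxylate F4. NaOMe in MeOH at 0 °C would epimerise C3 to the trans ester 12.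

Step 4 (asymmetric conjugate addition). Enantioface selection may be poor on this 6,7-disubstituted chromone, or protodeboronation of 7 may outrun transmetalation. The fallback replaces asymmetric catalysis by resolution; it sets out from 4 and returns at 8. Claisen–Schmidt condensation of 4 with 3,4,5-trimethoxybenzaldehyde (KOH, EtOH, rt) would give (E)-1-[4-(benzyloxy)-5-bromo-2-hydroxyphenyl]-3-(3,4,5-trimethoxyphenyl)prop-2-en-1-one F5. NaOAc in refluxing EtOH should close it by oxa-Michael addition to racemic 7-(benzyloxy)-6-bromo-2-(3,4,5-trimethoxyphenyl)chroman-4-one F6. Preparative chromatography on a chiral stationary phase (amylose tris(3,5-dimethylphenylcarbamate), supercritical CO2/MeOH) would deliver 8. The unwanted (R)-7-(benzyloxy)-6-bromo-2-(3,4,5-trimethoxyphenyl)chroman-4-one F7 would be returned to the racemate through the chalcone with the same base.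

Step 10 (debenzylation). The Lewis acid or the HCl it releases may attack the allyl group (hydrochlorination, double-bond migration), or the freed ortho-allylphenol may cyclise onto the alkene. The fallback removes the benzyl group before the alkene is present and ends with a base-labile ester; it sets out from 15 and returns at 17. BCl3 and pentamethylbenzene in CH2Cl2 at −78 °C would give (2S,3S)-5-bromo-3-methyl-2-(3,4,5-trimethoxyphenyl)-2,3-dihydrobenzofuran-6-ol F8. Ac2O and pyridine would give (2S,3S)-5-bromo-3-methyl-2-(3,4,5-trimethoxyphenyl)-2,3-dihydrobenzofuran-6-yl acetate F9, whose C–Br bond is also more reactive toward zerovalent palladium. Stille coupling with allyltributylstannane and Pd(PPh3)4 in toluene at 100 °C would give (2S,3S)-5-allyl-3-methyl-2-(3,4,5-trimethoxyphenyl)-2,3-dihydrobenzofuran-6-yl acetate F10. K2CO3 in MeOH at rt would then free the phenol 17 without moving the double bond.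

**Further compounds**

F1 | step 5 | 1-[4-(benzyloxy)-5-bromo-2-[(3,4,5-trimethoxybenzyl)oxy]phenyl]ethan-1-one | CC(=O)c1cc(Br)c(OCc2ccccc2)cc1OCc1cc(OC)c(OC)c(OC)c1
F2 | step 5 | methyl 2-[4-(benzyloxy)-5-bromo-2-[(3,4,5-trimethoxybenzyl)oxy]phenyl]acetate | COC(=O)Cc1cc(Br)c(OCc2ccccc2)cc1OCc1cc(OC)c(OC)c(OC)c1
F3 | step 5 | methyl 2-[4-(benzyloxy)-5-bromo-2-[(3,4,5-trimethoxybenzyl)oxy]phenyl]-2-diazoacetate | COC(=O)C(=[N+]=[N-])c1cc(Br)c(OCc2ccccc2)cc1OCc1cc(OC)c(OC)c(OC)c1
F4 | step 5 | methyl (2S,3R)-cis-6-(benzyloxy)-5-bromo-2-(3,4,5-trimethoxyphenyl)-2,3-dihydrobenzofuran-3-carboxylate | Brc1cc2c(cc1OCc1ccccc1)O[C@H](c1cc(OC)c(OC)c(OC)c1)[C@@H]2C(=O)OC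
F5 | step 4 | (E)-1-[4-(benzyloxy)-5-bromo-2-hydroxyphenyl]-3-(3,4,5-trimethoxyphenyl)prop-2-en-1-one | O=C(/C=C/c1cc(OC)c(OC)c(OC)c1)c1cc(Br)c(OCc2ccccc2)cc1O
F6 | step 4 | racemic 7-(benzyloxy)-6-bromo-2-(3,4,5-trimethoxyphenyl)chroman-4-one | O=C1CC(c2cc(OC)c(OC)c(OC)c2)Oc2cc(OCc3ccccc3)c(Br)cc21
F7 | step 4 | (R)-7-(benzyloxy)-6-bromo-2-(3,4,5-trimethoxyphenyl)chroman-4-one | O=C1C[C@H](c2cc(OC)c(OC)c(OC)c2)Oc2cc(OCc3ccccc3)c(Br)cc21
F8 | step 10 | (2S,3S)-5-bromo-3-methyl-2-(3,4,5-trimethoxyphenyl)-2,3-dihydrobenzofuran-6-ol | Brc1cc2c(cc1O)O[C@H](c1cc(OC)c(OC)c(OC)c1)[C@H]2C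
F9 | step 10 | (2S,3S)-5-bromo-3-methyl-2-(3,4,5-trimethoxyphenyl)-2,3-dihydrobenzofuran-6-yl acetate | Brc1cc2c(cc1OC(C)=O)O[C@H](c1cc(OC)c(OC)c(OC)c1)[C@H]2C
F10 | step 10 | (2S,3S)-5-allyl-3-methyl-2-(3,4,5-trimethoxyphenyl)-2,3-dihydrobenzofuran-6-yl acetate | C=CCc1cc2c(cc1OC(C)=O)O[C@H](c1cc(OC)c(OC)c(OC)c1)[C@H]2C
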